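**Retrosynthetic overview**

1. Target 16 ← hydrogenolysis of benzyl ether 15 ← fluoride/acid deprotection of the fully protected dihydrobenzofuran 13.
2. Ring B (O1–C2–C3–C3a–C7a), the only ring that is made, is closed last by the O1–C7a bond: acyclic ketone 11 → one-pot asymmetric transfer hydrogenation with dynamic kinetic resolution (sets C2 and C3), then displacement of fluoride at C7a by the new C2 alkoxide.
3. Enabling feature: C3 is both benzylic (to C3a) and α to the C2 carbonyl, so it epimerises freely; the oxygen on C2 lies four atoms (C2–C3–C3a–C7a) from C7a, which carries F between C7–OMe and C3a, so a 5-exo SNAr closes ring B.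
4. Ketone 11 ← deoxybenzoin 9 (C3–CH2O by hydroxymethylation, then trityl ether) ← C3–C3a bond by Pd coupling of arylboronate 7 with bromoketone 8; the boron enters by Ir C–H borylation ortho to F.
5. The side chain is installed first: aryllithium from 1 plus (R)-glycerate acetonide ester 2 (C2' from the chiral pool), then chelation-controlled reduction (C1').

Key step: step 8

Assumption: bromoketone 8 is treated as a catalogue compound; otherwise it is one α-bromination away from commercial 1-[4-(benzyloxy)-3-methoxyphenyl]ethan-1-one.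

**Route**

Step 1
Reactants: 1 4-bromo-1-fluoro-2-methoxybenzene; 2 methyl (4R)-2,2-dimethyl-1,3-dioxolane-4-carboxylate
Product: 4 (4-fluoro-3-methoxyphenyl)[(4R)-2,2-dimethyl-1,3-dioxolan-4-yl]methanone, via aryllithium 3 (not isolated)
Conditions: n-BuLi, THF, −78 °C; then cannulated into 2, THF, −78 °C; aq NH4Cl
Reagents that add atoms: none
Why: Br/Li exchange is faster than ortho-lithiation, and the aryllithium should add only once to the α-alkoxy ester because the chelated tetrahedral lithium alkoxide survives at −78 °C until the quench (acylation of an organolithium by an ester); the dioxolane stereocentre comes from 2 and is not touched.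

Step 2
Reactants: 4 (4-fluoro-3-methoxyphenyl)[(4R)-2,2-dimethyl-1,3-dioxolan-4-yl]methanone
Product: 5 (S)-(4-fluoro-3-methoxyphenyl)[(4R)-2,2-dimethyl-1,3-dioxolan-4-yl]methanol
Conditions: Zn(BH4)2 (ethereal solution), Et2O, −30 °C
Reagents that add atoms: none
Why: Chelation-controlled hydride reduction (Cram-chelate model): zinc bridges the carbonyl and the α-dioxolane oxygen and hydride enters from the face of the α-hydrogen, which should give the anti (erythro) alcohol and so sets C1' as S.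

Step 3
Reactants: 5 (S)-(4-fluoro-3-methoxyphenyl)[(4R)-2,2-dimethyl-1,3-dioxolan-4-yl]methanol
Product: 6 tert-butyl{(S)-[(4R)-2,2-dimethyl-1,3-dioxolan-4-yl](4-fluoro-3-methoxyphenyl)methoxy}dimethylsilane
Conditions: t-BuMe2SiOTf, 2,6-lutidine, CH2Cl2, 0 °C
Reagents that add atoms: tert-butyldimethylsilyl trifluoromethanesulfonate, CC(C)(C)[Si](C)(C)OS(=O)(=O)C(F)(F)F
Why: Silylation of a hindered secondary alcohol with a silyl triflate and a hindered pyridine base; no stereocentre is affected.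

Step 4
Reactants: 6 tert-butyl{(S)-[(4R)-2,2-dimethyl-1,3-dioxolan-4-yl](4-fluoro-3-methoxyphenyl)methoxy}dimethylsilane
Product: 7 2-{5-[(S)-{[tert-butyl(dimethyl)silyl]oxy}[(4R)-2,2-dimethyl-1,3-dioxolan-4-yl]methyl]-2-fluoro-3-methoxyphenyl}-4,4,5,5-tetramethyl-1,3,2-dioxaborolane
Conditions: B2pin2, [Ir(cod)OMe]2 (cat.), 4,4'-di-tert-butyl-2,2'-bipyridine (cat.), THF, 80 °C
Reagents that add atoms: bis(pinacolato)diboron, CC1(C)OB(OC1(C)C)B1OC(C)(C)C(C)(C)O1
Why: Ir-catalysed aromatic C–H borylation is sterically controlled and favoured next to fluorine, and since the C–H between OMe and the side chain and the C–H beside the branched side chain are both blocked, boron should enter at the carbon ortho to F (the future C3a).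

Step 5
Reactants: 7 2-{5-[(S)-{[tert-butyl(dimethyl)silyl]oxy}[(4R)-2,2-dimethyl-1,3-dioxolan-4-yl]methyl]-2-fluoro-3-methoxyphenyl}-4,4,5,5-tetramethyl-1,3,2-dioxaborolane; 8 1-[4-(benzyloxy)-3-methoxyphenyl]-2-bromoethan-1-one
Product: 9 1-[4-(benzyloxy)-3-methoxyphenyl]-2-{5-[(S)-{[tert-butyl(dimethyl)silyl]oxy}[(4R)-2,2-dimethyl-1,3-dioxolan-4-yl]methyl]-2-fluoro-3-methoxyphenyl}ethan-1-one
Conditions: Pd(OAc)2 (cat.), P(o-tol)3, K3PO4, THF/H2O, rt
Reagents that add atoms: none
Why: Suzuki–Miyaura-type coupling of an arylboronate with an α-bromo ketone (oxidative addition of C–Br to zerovalent palladium, transmetalation, reductive elimination) forms the C3–C3a bond; no stereocentre is formed.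

Step 6
Reactants: 9 1-[4-(benzyloxy)-3-methoxyphenyl]-2-{5-[(S)-{[tert-butyl(dimethyl)silyl]oxy}[(4R)-2,2-dimethyl-1,3-dioxolan-4-yl]methyl]-2-fluoro-3-methoxyphenyl}ethan-1-one
Product: 10 1-[4-(benzyloxy)-3-methoxyphenyl]-2-{5-[(S)-{[tert-butyl(dimethyl)silyl]oxy}[(4R)-2,2-dimethyl-1,3-dioxolan-4-yl]methyl]-2-fluoro-3-methoxyphenyl}-3-hydroxypropan-1-one (mixture of C2 epimers)
Conditions: (CH2O)n (1.1 equiv), K2CO3 (cat.), DMSO, rt
Reagents that add atoms: formaldehyde (as paraformaldehyde), C=O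
Why: Base-catalysed aldol addition of the doubly activated methylene to formaldehyde (hydroxymethylation) installs the CH2O carbon on C3, which forms as a mixture of epimers that step 8 is designed to converge.

Step 7
Reactants: 10 1-[4-(benzyloxy)-3-methoxyphenyl]-2-{5-[(S)-{[tert-butyl(dimethyl)silyl]oxy}[(4R)-2,2-dimethyl-1,3-dioxolan-4-yl]methyl]-2-fluoro-3-methoxyphenyl}-3-hydroxypropan-1-one
Product: 11 1-[4-(benzyloxy)-3-methoxyphenyl]-2-{5-[(S)-{[tert-butyl(dimethyl)silyl]oxy}[(4R)-2,2-dimethyl-1,3-dioxolan-4-yl]methyl]-2-fluoro-3-methoxyphenyl}-3-(triphenylmethoxy)propan-1-one (mixture of C2 epimers)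
Conditions: Ph3CCl, pyridine, DMAP (cat.), CH2Cl2, rt
Reagents that add atoms: trityl chloride, ClC(c1ccccc1)(c1ccccc1)c1ccccc1
Why: Tritylation of the primary alcohol gives an ether that cannot migrate under base and blocks the only other oxygen that could compete for ring closure; C3 remains a labile mixture.

Step 8
Reactants: 11 1-[4-(benzyloxy)-3-methoxyphenyl]-2-{5-[(S)-{[tert-butyl(dimethyl)silyl]oxy}[(4R)-2,2-dimethyl-1,3-dioxolan-4-yl]methyl]-2-fluoro-3-methoxyphenyl}-3-(triphenylmethoxy)propan-1-one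
Product: 13 (2R,3S)-2-[4-(benzyloxy)-3-methoxyphenyl]-5-[(S)-{[tert-butyl(dimethyl)silyl]oxy}[(4R)-2,2-dimethyl-1,3-dioxolan-4-yl]methyl]-7-methoxy-3-[(triphenylmethoxy)methyl]-2,3-dihydro-1-benzofuran, via syn-alcohol 12 (not isolated)
Conditions: RuCl[(R,R)-TsDPEN](p-cymene) (cat.), HCO2H/Et3N (1:1), DMF, 35 °C; volatiles removed; then t-BuOK, THF/DMPU, 65 °C
Reagents that add atoms: none
Why: The ruthenium hydride–amine catalyst transfers H−/H+ to the aryl ketone through a six-membered outer-sphere transition state while Et3N keeps the two C3 epimers of 11 in rapid equilibrium via the enol (asymmetric transfer hydrogenation with dynamic kinetic resolution; closest known type: reduction of α-aryl aryl ketones to 1,2-diaryl alkanols followed by intramolecular aryl ether formation). C2 is set by the catalyst: the (R,R)-ligand places the conjugated aryl next to the η6-arene and should give the (R)-carbinol. C3 is set by the substrate in the faster-reacting epimer, where hydride adds anti to the perpendicular C3-aryl group (Felkin–Anh), which should give syn-alcohol 12. t-BuOK then converts the C2 hydroxyl into the alkoxide, which attacks C7a and expels fluoride (SNAr, 5-exo closure of ring B: O1–C2–C3–C3a–C7a) with both centres untouched, so syn-12 should become the trans-2,3 ring of 13. The step needs epimerisation at C3 to outrun reduction of the slower epimer and β-elimination of the trityloxy group, which the amine-buffered formate medium is meant to secure. It also needs attack by the C2 oxygen only, which the trityl and silyl ethers guarantee, and C7a carries the only fluoride.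

Step 9
Reactants: 13 (2R,3S)-2-[4-(benzyloxy)-3-methoxyphenyl]-5-[(S)-{[tert-butyl(dimethyl)silyl]oxy}[(4R)-2,2-dimethyl-1,3-dioxolan-4-yl]methyl]-7-methoxy-3-[(triphenylmethoxy)methyl]-2,3-dihydro-1-benzofuran
Product: 15 (1S,2R)-1-{(2R,3S)-2-[4-(benzyloxy)-3-methoxyphenyl]-3-(hydroxymethyl)-7-methoxy-2,3-dihydro-1-benzofuran-5-yl}propane-1,2,3-triol, via carbinol 14 (not isolated)
Conditions: Bu4NF, THF, rt; then AcOH/H2O (4:1), 40 °C
Reagents that add atoms: none
Why: Fluoride cleaves the silyl ether and dilute acetic acid then hydrolyses the trityl ether and the acetonide (deprotection), conditions mild enough to leave the benzyl ether, the benzylic C–O bonds and all four stereocentres untouched.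

Step 10
Reactants: 15 (1S,2R)-1-{(2R,3S)-2-[4-(benzyloxy)-3-methoxyphenyl]-3-(hydroxymethyl)-7-methoxy-2,3-dihydro-1-benzofuran-5-yl}propane-1,2,3-triol
Product: 16 (1S,2R)-1-[(2R,3S)-2-(4-hydroxy-3-methoxyphenyl)-3-(hydroxymethyl)-7-methoxy-2,3-dihydro-1-benzofuran-5-yl]propane-1,2,3-triol
Conditions: H2 (1 atm), 10% Pd/C, EtOAc/EtOH, rt
Reagents that add atoms: none
Why: Hydrogenolysis of the aryl benzyl ether over palladium in neutral medium should be much faster than cleavage of the benzylic C–O bonds at C2 and C1', so the phenol is freed with the stereocentres intact.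

**Compound list**

1 | 4-bromo-1-fluoro-2-methoxybenzene | COc1cc(Br)ccc1F | starting material
2 | methyl (4R)-2,2-dimethyl-1,3-dioxolane-4-carboxylate | COC(=O)[C@H]1COC(C)(C)O1 | starting material
3 | (4-fluoro-3-methoxyphenyl)lithium | [Li]c1ccc(F)c(OC)c1 | intermediate
4 | (4-fluoro-3-methoxyphenyl)[(4R)-2,2-dimethyl-1,3-dioxolan-4-yl]methanone | COc1cc(C(=O)[C@H]2COC(C)(C)O2)ccc1F | intermediate
5 | (S)-(4-fluoro-3-methoxyphenyl)[(4R)-2,2-dimethyl-1,3-dioxolan-4-yl]methanol | COc1cc([C@H](O)[C@H]2COC(C)(C)O2)ccc1F | intermediate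
6 | tert-butyl{(S)-[(4R)-2,2-dimethyl-1,3-dioxolan-4-yl](4-fluoro-3-methoxyphenyl)methoxy}dimethylsilane | COc1cc([C@H](O[Si](C)(C)C(C)(C)C)[C@H]2COC(C)(C)O2)ccc1F | intermediate
7 | 2-{5-[(S)-{[tert-butyl(dimethyl)silyl]oxy}[(4R)-2,2-dimethyl-1,3-dioxolan-4-yl]methyl]-2-fluoro-3-methoxyphenyl}-4,4,5,5-tetramethyl-1,3,2-dioxaborolane | COc1cc([C@H](O[Si](C)(C)C(C)(C)C)[C@H]2COC(C)(C)O2)cc(B2OC(C)(C)C(C)(C)O2)c1F | intermediate
8 | 1-[4-(benzyloxy)-3-methoxyphenyl]-2-bromoethan-1-one | COc1cc(C(=O)CBr)ccc1OCc1ccccc1 | starting material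
9 | 1-[4-(benzyloxy)-3-methoxyphenyl]-2-{5-[(S)-{[tert-butyl(dimethyl)silyl]oxy}[(4R)-2,2-dimethyl-1,3-dioxolan-4-yl]methyl]-2-fluoro-3-methoxyphenyl}ethan-1-one | COc1cc(C(=O)Cc2cc([C@H](O[Si](C)(C)C(C)(C)C)[C@H]3COC(C)(C)O3)cc(OC)c2F)ccc1OCc1ccccc1 | intermediate
10 | 3-hydroxy analogue of 9: …-3-hydroxypropan-1-one, C2 epimers | COc1cc(C(=O)C(CO)c2cc([C@H](O[Si](C)(C)C(C)(C)C)[C@H]3COC(C)(C)O3)cc(OC)c2F)ccc1OCc1ccccc1 | intermediate
11 | trityl ether of 10: …-3-(triphenylmethoxy)propan-1-one, C2 epimers | COc1cc(C(=O)C(COC(c3ccccc3)(c3ccccc3)c3ccccc3)c2cc([C@H](O[Si](C)(C)C(C)(C)C)[C@H]3COC(C)(C)O3)cc(OC)c2F)ccc1OCc1ccccc1 | intermediate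
12 | (1R,2S)-1-[4-(benzyloxy)-3-methoxyphenyl]-2-{5-[(S)-{[tert-butyl(dimethyl)silyl]oxy}[(4R)-2,2-dimethyl-1,3-dioxolan-4-yl]methyl]-2-fluoro-3-methoxyphenyl}-3-(triphenylmethoxy)propan-1-ol | COc1cc([C@H](O)[C@H](COC(c3ccccc3)(c3ccccc3)c3ccccc3)c2cc([C@H](O[Si](C)(C)C(C)(C)C)[C@H]3COC(C)(C)O3)cc(OC)c2F)ccc1OCc1ccccc1 | intermediate
13 | (2R,3S)-2-[4-(benzyloxy)-3-methoxyphenyl]-5-[(S)-{[tert-butyl(dimethyl)silyl]oxy}[(4R)-2,2-dimethyl-1,3-dioxolan-4-yl]methyl]-7-methoxy-3-[(triphenylmethoxy)methyl]-2,3-dihydro-1-benzofuran | COc1cc([C@@H]2Oc3c(OC)cc([C@H](O[Si](C)(C)C(C)(C)C)[C@H]4COC(C)(C)O4)cc3[C@H]2COC(c4ccccc4)(c4ccccc4)c4ccccc4)ccc1OCc1ccccc1 | intermediate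
14 | (S)-{(2R,3S)-2-[4-(benzyloxy)-3-methoxyphenyl]-7-methoxy-3-[(triphenylmethoxy)methyl]-2,3-dihydro-1-benzofuran-5-yl}[(4R)-2,2-dimethyl-1,3-dioxolan-4-yl]methanol | COc1cc([C@@H]2Oc3c(OC)cc([C@H](O)[C@H]4COC(C)(C)O4)cc3[C@H]2COC(c4ccccc4)(c4ccccc4)c4ccccc4)ccc1OCc1ccccc1 | intermediate
15 | (1S,2R)-1-{(2R,3S)-2-[4-(benzyloxy)-3-methoxyphenyl]-3-(hydroxymethyl)-7-methoxy-2,3-dihydro-1-benzofuran-5-yl}propane-1,2,3-triol | COc1cc([C@@H]2Oc3c(OC)cc([C@H](O)[C@H](O)CO)cc3[C@H]2CO)ccc1OCc1ccccc1 | intermediate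
16 | (1S,2R)-1-[(2R,3S)-2-(4-hydroxy-3-methoxyphenyl)-3-(hydroxymethyl)-7-methoxy-2,3-dihydro-1-benzofuran-5-yl]propane-1,2,3-triol | COc1cc([C@@H]2Oc3c(OC)cc([C@H](O)[C@H](O)CO)cc3[C@H]2CO)ccc1O | target

**Totals and risks**

Total step count: 10. Longest linear sequence: 10 steps (from 1).

Steps most likely to fail:

Step 8. Equilibration of the C3 epimers may be too slow relative to hydride transfer, eroding the syn/anti ratio; the enolising ketone may lose trityloxide by β-elimination; fluoride displacement on the electron-rich ring may be slow. Fallback: the two centres are set by an auxiliary-controlled aldol instead of a ketone reduction. Setting out from boronate 7, Pd-catalysed coupling with ethyl bromoacetate (Pd(OAc)2, P(o-tol)3, K3PO4, THF/H2O) should give the ethyl arylacetate F1. LiOH (THF/H2O) should then give the arylacetic acid F2. Pivaloyl chloride/Et3N followed by lithiated (R)-4-benzyl-1,3-oxazolidin-2-one should give the N-acyl oxazolidinone F3. Bu2BOTf/i-Pr2NEt and then 4-(benzyloxy)-3-methoxybenzaldehyde (Evans syn-aldol through the (Z)-boron enolate and a chair transition state) should give the syn-aldol adduct F4, with the (R)-auxiliary chosen to deliver the same C2/C3 arrangement. LiBH4 (THF/MeOH, 0 °C) should release the auxiliary and give the 1,3-diol F5. Ph3CCl/pyridine on the primary hydroxyl then gives alcohol 12, which is cyclised with t-BuOK as in step 8, rejoining the route at 13.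

Step 5. Protodeboronation of the ortho-fluoro arylboronate, or base-induced alkylation and self-condensation of the bromoketone, may outpace transmetalation. Fallback: the coupling polarity is reversed to a ketone-enolate arylation. Setting out from 7, ipso-bromodeboronation (1,3-dibromo-5,5-dimethylhydantoin, NaOMe (cat.), MeCN, rt) should give the aryl bromide F6. Pd-catalysed α-arylation of commercial 1-[4-(benzyloxy)-3-methoxyphenyl]ethan-1-one (Pd2(dba)3, Xantphos, K3PO4, toluene, 80 °C) then rejoins the route at deoxybenzoin 9.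

Step 6. A second hydroxymethylation, or base-induced dehydration of the aldol to the α-methylene ketone, may compete. Fallback: the free enolate is avoided. Setting out from 9, Me3SiOTf/Et3N (CH2Cl2, 0 °C) should give the (Z)-silyl enol ether F7. A Mukaiyama aldol with aqueous formaldehyde catalysed by Sc(OTf)3 (THF/H2O, rt) then rejoins the route at 10.

**Further compounds**

F1 | step 8 | ethyl 2-{5-[(S)-{[tert-butyl(dimethyl)silyl]oxy}[(4R)-2,2-dimethyl-1,3-dioxolan-4-yl]methyl]-2-fluoro-3-methoxyphenyl}acetate | CCOC(=O)Cc1cc([C@H](O[Si](C)(C)C(C)(C)C)[C@H]2COC(C)(C)O2)cc(OC)c1F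
F2 | step 8 | 2-{5-[(S)-{[tert-butyl(dimethyl)silyl]oxy}[(4R)-2,2-dimethyl-1,3-dioxolan-4-yl]methyl]-2-fluoro-3-methoxyphenyl}acetic acid | OC(=O)Cc1cc([C@H](O[Si](C)(C)C(C)(C)C)[C@H]2COC(C)(C)O2)cc(OC)c1F
F3 | step 8 | (4R)-4-benzyl-3-(2-{5-[(S)-{[tert-butyl(dimethyl)silyl]oxy}[(4R)-2,2-dimethyl-1,3-dioxolan-4-yl]methyl]-2-fluoro-3-methoxyphenyl}acetyl)-1,3-oxazolidin-2-one | O=C(Cc1cc([C@H](O[Si](C)(C)C(C)(C)C)[C@H]2COC(C)(C)O2)cc(OC)c1F)N1[C@H](Cc2ccccc2)COC1=O
F4 | step 8 | (4R)-4-benzyl-3-[(2R,3R)-3-[4-(benzyloxy)-3-methoxyphenyl]-2-{5-[(S)-{[tert-butyl(dimethyl)silyl]oxy}[(4R)-2,2-dimethyl-1,3-dioxolan-4-yl]methyl]-2-fluoro-3-methoxyphenyl}-3-hydroxypropanoyl]-1,3-oxazolidin-2-one | COc1cc([C@H](O)[C@H](C(=O)N2[C@H](Cc3ccccc3)COC2=O)c2cc([C@H](O[Si](C)(C)C(C)(C)C)[C@H]3COC(C)(C)O3)cc(OC)c2F)ccc1OCc1ccccc1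
F5 | step 8 | (1R,2S)-1-[4-(benzyloxy)-3-methoxyphenyl]-2-{5-[(S)-{[tert-butyl(dimethyl)silyl]oxy}[(4R)-2,2-dimethyl-1,3-dioxolan-4-yl]methyl]-2-fluoro-3-methoxyphenyl}propane-1,3-diol | COc1cc([C@H](O)[C@H](CO)c2cc([C@H](O[Si](C)(C)C(C)(C)C)[C@H]3COC(C)(C)O3)cc(OC)c2F)ccc1OCc1ccccc1
F6 | step 5 | {(S)-(3-bromo-4-fluoro-5-methoxyphenyl)[(4R)-2,2-dimethyl-1,3-dioxolan-4-yl]methoxy}(tert-butyl)dimethylsilane | COc1cc([C@H](O[Si](C)(C)C(C)(C)C)[C@H]2COC(C)(C)O2)cc(Br)c1F
F7 | step 6 | (Z)-trimethylsilyl enol ether of 9 | COc1cc(/C(O[Si](C)(C)C)=C/c2cc([C@H](O[Si](C)(C)C(C)(C)C)[C@H]3COC(C)(C)O3)cc(OC)c2F)ccc1OCc1ccccc1
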